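## Structural features

The target 11 (C21H24O7) is a depside: two benzene rings held together by a single aryl ester and by nothing else. Ring A is a 2-hydroxy-4-methoxy-6-methylbenzoyl (everninoyl) unit. Ring B is 2,4-dihydroxy-6-pentylbenzoic acid (olivetolic acid), which carries the ring A acyl group on O4. There is no stereocentre, so no stereocentres stand next to each other, and no ring has to be built; the problem is regiochemistry on two tetrasubstituted arenes and functional-group tolerance. The fragile points are the depside ester and the ring B salicylic acid. The ester is an aryl ester and therefore an activated acyl donor, although its carbonyl carbon is screened by the C2 oxygen and the C6 methyl group of ring A. The salicylic acid loses CO2 on heating, above all in acid. The real difficulty is telling like functions apart: of four phenolic oxygens, one (ring B O4) must be acylated by a di-ortho-substituted benzoic acid and one (ring A O4) methylated, while the two chelated hydroxyls and one of the two carboxyl groups must end up free. The key step exploits ring B C1, whose carboxyl sits between the C2 hydroxyl and the C6 pentyl chain and para to O4. Without that carbon, ring B is 5-pentylresorcinol with O2 and O4 related by symmetry, so it can be acylated unprotected, and the hydroxyl left over is the group that steers CO2 to C1.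

## Logic of the disconnections

**11 ⇒ 10.** The bond cut is ring A O2–CH2Ph, so the last forward step removes a benzyl ether. The ring A hydroxyl must be masked up to that point: free, it would sit ortho to the depside carbonyl, assist acyl transfer and offer magnesium a second site for carboxylation. Benzyl is preferred to an acetal (acid for removal, decarboxylation risk), to a silyl ether (unlikely to last at 120 °C beside methoxide) and to a second methyl ether (not removable next to the C4 methyl ether). The forward step must cleave only a benzylic C–O bond, which the aryl ester and the free acid tolerate.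

**10 ⇒ 8 (through 9).** The bond cut is ring B C1–CO2H. This is the strategic cut: it removes the only carboxyl that would need an ester protecting group, and it turns ring B into a mono-acylated symmetric resorcinol. The forward step must bring CO2 to the carbon ortho to the free hydroxyl and next to the pentyl chain, not to C3 or C5, and the aryl ester must outlast a magnesium methoxide-type reagent in hot DMF. A halogen block at ring B C3 was weighed as a design change to 8 and rejected: it cannot be placed selectively between the two oxygens of 6 without extra steps and would be labile at 120 °C. 8 is therefore kept with the benzyl ether as its only protecting group.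

**8 ⇒ 5 + 6 (through 7).** The bond cut is the acyl C–O bond of the depside. It divides the molecule into two pieces of similar size, each one ring. Because the two hydroxyls of 6 are equivalent, no regiochemical question arises, only mono- against bis-acylation. The forward step must transfer a di-ortho-substituted aroyl group, so the acid is activated as the chloride 7 and 6 is used in excess.

**5 ⇒ 4.** The carboxyl O–CH3 bond is cut, so the acid is carried as its methyl ester through the two alkylations. This allows an inexpensive, stable ester to serve as starting point. The forward step must hydrolyse an ester whose carbonyl is flanked by two ortho substituents.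

**4 ⇒ 2 + 3.** The ring A O2–CH2Ph bond is cut. The benzyl group enters by alkylation with 3 once the other hydroxyl is already capped, so no selectivity is needed, only forcing conditions to break the hydrogen bond to the ester.

**2 ⇒ 1.** The ring A O4–CH3 bond is cut. In 1 the C2 hydroxyl is chelated to the ester carbonyl and the C4 hydroxyl is not, so the order "methyl first, benzyl second" sets the ring A oxygen pattern without a protecting group. The forward step must stop cleanly at mono-methylation.

## Other disconnections considered

**Alternative 1:** The cut runs through ring A: its C1–C6 bond is opened, so the aromatic ring becomes a 3,5,7-trioxooctanoyl chain on ring B O4, as in benzyl 2-hydroxy-6-pentyl-4-[(3,5,7-trioxooctanoyl)oxy]benzoate A1. Forward, the C2 methylene of A1 would add as an enolate to the C7 ketone; loss of water and enolization would give the orsellinate benzyl 4-(2,4-dihydroxy-6-methylbenzoyloxy)-2-hydroxy-6-pentylbenzoate A2.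
- In favour: the route is biomimetic. The ester bond would be made from an unhindered acyl donor, so the hindered aroyl transfer of step 4 is avoided; on that point it is better than the chosen plan. Ring B arrives with its carboxyl in place, so the C1/C3 question of step 5 does not exist; that too is a better point.
- Against: A1 is an aryl ester of a β-keto acid. The base needed for the aldol can instead trigger lactonization through an enol oxygen with expulsion of the ring B phenoxide, or fragmentation towards an acylketene. A2 carries a free ring A O4 hydroxyl, so a selective methylation in the presence of two other phenols is still required before hydrogenolysis.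
- Comparison: structurally it builds a ring where the chosen plan builds none. Mechanistically it relies on enolate chemistry next to an activated ester, against a chelation-directed aromatic substitution. The polyketone chain and the extra methylation should make it about three steps longer than the six of the chosen plan. The final hydrogenolysis is equal in both.

**Alternative 2:** The depside is cut on the other side of the ester oxygen, at the O–C4 bond of ring B. 4-Methoxy-2-(methoxymethoxy)-6-methylbenzoic acid A3 and [4-(tert-butoxycarbonyl)-3-(methoxymethoxy)-5-pentylphenyl]boronic acid A4 would be joined by Cu(OTf)2 under air (Chan–Lam-type oxidative C–O coupling). The product would be tert-butyl 4-{[4-methoxy-2-(methoxymethoxy)-6-methylbenzoyl]oxy}-2-(methoxymethoxy)-6-pentylbenzoate A5, and acid would then remove the tert-butyl ester and both acetals in one operation.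
- In favour: the carboxylate is the nucleophile, so the shielding of the ring A carbonyl matters little; that is better than step 4. The ring B pattern is fixed before the coupling, which is better than step 5 on regiocontrol. The one-step global deprotection equals the one-step end game of the chosen plan.
- Against: A4 is costly. The oxygen at ring B C4, which 6 supplies for free, would have to be differentiated from O2, converted to a triflate and replaced by boron, only to be reintroduced. The carboxyl would also need a tert-butyl ester. Oxidative O-arylation of a di-ortho-substituted, electron-rich acid is at the edge of what this coupling is known for, and protodeboronation and oxidative hydroxylation of A4 would compete. The acidic deprotection also exposes the salicylic acid to decarboxylation.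
- Comparison: structurally it makes the same C–O linkage from the opposite polarity. Mechanistically it depends on transmetalation and reductive elimination at copper instead of classical acyl transfer. It is expected to need roughly ten steps against six.

**Alternative 3:** Ring B is taken apart at C1–C2 and C5–C6. The four-carbon diene already carries the ring A ester: 4-methoxy-4-[(trimethylsilyl)oxy]buta-1,3-dien-2-yl 2-(benzyloxy)-4-methoxy-6-methylbenzoate A6. The two-carbon dienophile carries pentyl chain and carboxyl: benzyl oct-2-ynoate A7. Diels–Alder addition, loss of methanol from the cycloadduct and desilylation would give benzyl 4-[2-(benzyloxy)-4-methoxy-6-methylbenzoyloxy]-2-hydroxy-6-pentylbenzoate A8.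
- In favour: the polarity match (the CH2 terminus of A6 to the β-carbon of A7) fixes the ring B substitution pattern, which is better defined than the C1/C3 choice of step 5. A8 needs a single hydrogenolysis, an end game equal to that of the chosen plan.
- Against: A6 would have to be made by γ-deprotonation and O-silylation of an enol ester, where strong base invites acyl transfer or cleavage. Its 3-acyloxy group makes it less electron-rich than the usual bis(silyloxy) dienes. A7, a β-alkyl ynoate, is a sluggish dienophile, so heat would be needed that a silyl ketene acetal may not survive. Aromatization could also proceed by loss of silanol instead of methanol, leaving a methyl ether on ring B O2.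
- Comparison: structurally it forms two C–C bonds and a ring against one C–C bond. Mechanistically a thermal cycloaddition replaces a directed carboxylation. It is expected to be about two steps longer than the chosen plan and to carry more risk in the diene.

Key step: step 5

Remark on the chemistry: the target is achiral; 8 and 10 were re-derived from 11 atom by atom and needed no correction.

## Route

Step 1
Reactants: 1 methyl orsellinate (methyl 2,4-dihydroxy-6-methylbenzoate)
Product: 2 methyl everninate (methyl 2-hydroxy-4-methoxy-6-methylbenzoate)
Conditions: MeI (1.05 equiv), K2CO3 (1.1 equiv), acetone, 40 °C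
Reagents that add atoms: iodomethane, CI
Why: Williamson ether synthesis; the C2 hydroxyl is tied up in a hydrogen bond to the ester carbonyl and is the less acidic and less nucleophilic of the two, so one equivalent of MeI should alkylate the C4 hydroxyl selectively.

Step 2
Reactants: 2 methyl everninate; 3 benzyl bromide
Product: 4 methyl 2-(benzyloxy)-4-methoxy-6-methylbenzoate
Conditions: BnBr (1.2 equiv), K2CO3 (2 equiv), DMF, 70 °C
Reagents that add atoms: none
Why: Williamson ether synthesis on the chelated phenol; the polar aprotic solvent and heat break the hydrogen bond, and no other nucleophilic site remains in 2.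

Step 3
Reactants: 4 methyl 2-(benzyloxy)-4-methoxy-6-methylbenzoate
Product: 5 2-(benzyloxy)-4-methoxy-6-methylbenzoic acid
Conditions: KOH (10 equiv), DMSO–H2O (4:1), 90 °C; then 1 M HCl, 0 °C
Reagents that add atoms: potassium hydroxide, [K+].[OH-]
Why: Saponification of a hindered ester; poorly solvated hydroxide in aqueous DMSO should overcome the shielding by the two ortho substituents, the aryl benzyl and methyl ethers are inert to hydroxide, and cold acidification avoids protodecarboxylation of the electron-rich acid.

Step 4
Reactants: 5 2-(benzyloxy)-4-methoxy-6-methylbenzoic acid; 6 olivetol (5-pentylbenzene-1,3-diol)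
Product: 8 3-hydroxy-5-pentylphenyl 2-(benzyloxy)-4-methoxy-6-methylbenzoate, via 2-(benzyloxy)-4-methoxy-6-methylbenzoyl chloride 7 (not isolated)
Conditions: (COCl)2 (1.2 equiv), cat. DMF, CH2Cl2, 0 °C to rt, evaporate; then slow addition to 6 (3 equiv), Et3N (1.5 equiv), DMAP (0.1 equiv), CH2Cl2, 0 °C to rt
Reagents that add atoms: none
Why: Acid chloride formation through the chloroiminium salt, then base-mediated O-acylation of a phenol with nucleophilic catalysis by DMAP; the two hydroxyls of 6 are equivalent, so only mono- against bis-acylation needs control, which the threefold excess of 6 and slow addition of 7 should provide, and basic conditions favour O- over C-acylation.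

Step 5
Reactants: 8 3-hydroxy-5-pentylphenyl 2-(benzyloxy)-4-methoxy-6-methylbenzoate
Product: 10 4-[2-(benzyloxy)-4-methoxy-6-methylbenzoyloxy]-2-hydroxy-6-pentylbenzoic acid, via magnesium salicylate chelate 9 (not isolated)
Conditions: MeOMgOCO2Me (2 M in DMF, 4 equiv), 120 °C, N2; then ice-cold 1 M HCl
Reagents that add atoms: magnesium methyl carbonate (methoxymagnesium methyl carbonate), COC(=O)O[Mg]OC
Why: Kolbe–Schmitt-type ortho-carboxylation with magnesium methyl carbonate, a reaction type established for resorcinols, resorcinol mono-ethers and other activated phenols. The phenol of 8 exchanges for methoxide on magnesium, and the methyl carbonate ligand on the same magnesium delivers CO2 to an ortho carbon through a six-membered cyclic transition state; rearomatization gives the magnesium salicylate chelate 9, whose stability pulls the reversible carboxylation forward. No ring of the skeleton closes and no stereocentre is created; the only new skeletal bond is ring B C1–CO2H. Because delivery is intramolecular from the phenoxide-bound magnesium, only the ortho carbons C1 and C3 are within reach and the para carbon C5 is not. C1 should be preferred because it lies para to the acyloxy oxygen, where lone-pair donation is felt most and inductive withdrawal least, and next to the donating pentyl chain, whereas C3 sits directly beside the inductively withdrawing ester oxygen and is screened by the aroyl group twisted out of the ring B plane. The ester should survive because its carbonyl carbon is shielded by the benzyloxy and methyl groups in both ortho positions of ring A, and ring A has no free phenol through which magnesium could direct a second carboxylation. Cold acidification should release 10 without decarboxylation.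

Step 6
Reactants: 10 4-[2-(benzyloxy)-4-methoxy-6-methylbenzoyloxy]-2-hydroxy-6-pentylbenzoic acid
Product: 11 2-hydroxy-4-[(2-hydroxy-4-methoxy-6-methylbenzoyl)oxy]-6-pentylbenzoic acid (target)
Conditions: H2 (1 atm), 10% Pd/C, EtOAc, rt
Reagents that add atoms: none
Why: Heterogeneous hydrogenolysis of an aryl benzyl ether; the aryl ester has no benzylic C–O bond, the acid, the methyl ether and both arenes are inert at 1 atm and rt, and the neutral medium avoids decarboxylation of the salicylic acid.

## Compound list

1 | methyl orsellinate (methyl 2,4-dihydroxy-6-methylbenzoate) | COC(=O)c1c(C)cc(O)cc1O | starting material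
2 | methyl everninate (methyl 2-hydroxy-4-methoxy-6-methylbenzoate) | COC(=O)c1c(C)cc(OC)cc1O | intermediate
3 | benzyl bromide | BrCc1ccccc1 | starting material
4 | methyl 2-(benzyloxy)-4-methoxy-6-methylbenzoate | COC(=O)c1c(C)cc(OC)cc1OCc1ccccc1 | intermediate
5 | 2-(benzyloxy)-4-methoxy-6-methylbenzoic acid | OC(=O)c1c(C)cc(OC)cc1OCc1ccccc1 | intermediate
6 | olivetol (5-pentylbenzene-1,3-diol) | CCCCCc1cc(O)cc(O)c1 | starting material
7 | 2-(benzyloxy)-4-methoxy-6-methylbenzoyl chloride | ClC(=O)c1c(C)cc(OC)cc1OCc1ccccc1 | intermediate
8 | 3-hydroxy-5-pentylphenyl 2-(benzyloxy)-4-methoxy-6-methylbenzoate | CCCCCc1cc(O)cc(OC(=O)c2c(C)cc(OC)cc2OCc2ccccc2)c1 | intermediate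
9 | magnesium salicylate chelate of 10 (magnesium bridging the C2 phenoxide and the C1 carboxylate of ring B) | CCCCCc1cc(OC(=O)c2c(C)cc(OC)cc2OCc2ccccc2)cc2O[Mg]OC(=O)c12 | intermediate
10 | 4-[2-(benzyloxy)-4-methoxy-6-methylbenzoyloxy]-2-hydroxy-6-pentylbenzoic acid | CCCCCc1cc(OC(=O)c2c(C)cc(OC)cc2OCc2ccccc2)cc(O)c1C(=O)O | intermediate
11 | 2-hydroxy-4-[(2-hydroxy-4-methoxy-6-methylbenzoyl)oxy]-6-pentylbenzoic acid | CCCCCc1cc(OC(=O)c2c(C)cc(OC)cc2O)cc(O)c1C(=O)O | target

## Step count and least certain steps

Total step count: 6. Longest linear sequence: 6 steps (1 → 2 → 4 → 5 → 8 → 10 → 11); 3 and 6 enter as purchased.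

**Step 5 (key step).** Three things may go wrong:
- misdirected carboxylation at C3, because C1 and C3 are both ortho to the directing hydroxyl and differ only in which neighbour is pentyl and which is acyloxy;
- slow carboxylation, because an acyloxyphenol is less electron-rich than a resorcinol;
- acyl transfer from the depside ester to methoxide or to a second phenoxide at 120 °C.

Fallback: carboxylate before esterifying. Setting out from 6, magnesium methyl carbonate in DMF at 120 °C (the well-precedented resorcinol case) should give 2,4-dihydroxy-6-pentylbenzoic acid F1. Alkylation of its carboxylate with 3 and KHCO3 in DMF should give benzyl 2,4-dihydroxy-6-pentylbenzoate F2. Its non-chelated C4 hydroxyl would be acylated with 7 (made from 5 as in step 4; Et3N, DMAP, CH2Cl2) to give benzyl 4-[2-(benzyloxy)-4-methoxy-6-methylbenzoyloxy]-2-hydroxy-6-pentylbenzoate F3. Hydrogenolysis over Pd/C would remove both benzyl groups and return to the route at 11.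

**Step 4.** Over-acylation to the bis-ester and a statistical product mixture are the main risks. The di-ortho-substituted acid chloride also transfers its acyl group slowly, which gives hydrolysis and anhydride formation time to compete.

Fallback: move the statistical step to a cheap reagent. Setting out from 6, one equivalent of tert-butyldimethylsilyl chloride with imidazole in DMF should give 3-[(tert-butyldimethylsilyl)oxy]-5-pentylphenol F4. Its single hydroxyl can be acylated to completion with 7 (Et3N, DMAP, CH2Cl2, reflux if needed) to give 3-[(tert-butyldimethylsilyl)oxy]-5-pentylphenyl 2-(benzyloxy)-4-methoxy-6-methylbenzoate F5. Desilylation with n-Bu4NF buffered with acetic acid in THF at 0 °C returns to the route at 8.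

**Step 3.** Incomplete hydrolysis is likely, because attack at the carbonyl carbon is blocked on both faces by the ortho substituents. Forcing the temperature invites decarboxylation on acidification.

Fallback: a redox detour that attacks with small hydride. Setting out from 4, LiAlH4 in THF at 0 °C should give [2-(benzyloxy)-4-methoxy-6-methylphenyl]methanol F6. MnO2 in CH2Cl2 should oxidise it to 2-(benzyloxy)-4-methoxy-6-methylbenzaldehyde F7. Pinnick oxidation (NaClO2, NaH2PO4, 2-methyl-2-butene, t-BuOH–H2O) returns to the route at 5.

**Step 1.** Site selectivity may erode: methylation of the chelated hydroxyl as well, or incomplete conversion that leaves 1 to be dibenzylated in step 2, with products of similar polarity.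

Fallback: exhaustive methylation followed by chelation-controlled mono-demethylation. Setting out from 1, excess MeI and K2CO3 in DMF at 60 °C should give methyl 2,4-dimethoxy-6-methylbenzoate F8. BCl3 in CH2Cl2 from −78 to 0 °C should cleave only the methyl ether ortho to the ester carbonyl, through a six-membered boron chelate, and return to the route at 2.

## Further compounds

F1 | step 5 | 2,4-dihydroxy-6-pentylbenzoic acid (olivetolic acid) | CCCCCc1cc(O)cc(O)c1C(=O)O
F2 | step 5 | benzyl 2,4-dihydroxy-6-pentylbenzoate | CCCCCc1cc(O)cc(O)c1C(=O)OCc1ccccc1
F3 | step 5 | benzyl 4-[2-(benzyloxy)-4-methoxy-6-methylbenzoyloxy]-2-hydroxy-6-pentylbenzoate | CCCCCc1cc(OC(=O)c2c(C)cc(OC)cc2OCc2ccccc2)cc(O)c1C(=O)OCc1ccccc1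
F4 | step 4 | 3-[(tert-butyldimethylsilyl)oxy]-5-pentylphenol | CCCCCc1cc(O)cc(O[Si](C)(C)C(C)(C)C)c1
F5 | step 4 | 3-[(tert-butyldimethylsilyl)oxy]-5-pentylphenyl 2-(benzyloxy)-4-methoxy-6-methylbenzoate | CCCCCc1cc(O[Si](C)(C)C(C)(C)C)cc(OC(=O)c2c(C)cc(OC)cc2OCc2ccccc2)c1
F6 | step 3 | [2-(benzyloxy)-4-methoxy-6-methylphenyl]methanol | OCc1c(C)cc(OC)cc1OCc1ccccc1
F7 | step 3 | 2-(benzyloxy)-4-methoxy-6-methylbenzaldehyde | O=Cc1c(C)cc(OC)cc1OCc1ccccc1
F8 | step 1 | methyl 2,4-dimethoxy-6-methylbenzoate | COC(=O)c1c(C)cc(OC)cc1OC
A1 | alternative 1 | benzyl 2-hydroxy-6-pentyl-4-[(3,5,7-trioxooctanoyl)oxy]benzoate | CCCCCc1cc(OC(=O)CC(=O)CC(=O)CC(C)=O)cc(O)c1C(=O)OCc1ccccc1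
A2 | alternative 1 | benzyl 4-(2,4-dihydroxy-6-methylbenzoyloxy)-2-hydroxy-6-pentylbenzoate | Cc1cc(O)cc(O)c1C(=O)Oc1cc(O)c(C(=O)OCc2ccccc2)c(CCCCC)c1
A3 | alternative 2 | 4-methoxy-2-(methoxymethoxy)-6-methylbenzoic acid | COCOc1cc(OC)cc(C)c1C(=O)O
A4 | alternative 2 | [4-(tert-butoxycarbonyl)-3-(methoxymethoxy)-5-pentylphenyl]boronic acid | CCCCCc1cc(B(O)O)cc(OCOC)c1C(=O)OC(C)(C)C
A5 | alternative 2 | tert-butyl 4-{[4-methoxy-2-(methoxymethoxy)-6-methylbenzoyl]oxy}-2-(methoxymethoxy)-6-pentylbenzoate | CCCCCc1cc(OC(=O)c2c(C)cc(OC)cc2OCOC)cc(OCOC)c1C(=O)OC(C)(C)C
A6 | alternative 3 | 4-methoxy-4-[(trimethylsilyl)oxy]buta-1,3-dien-2-yl 2-(benzyloxy)-4-methoxy-6-methylbenzoate | C=C(OC(=O)c1c(C)cc(OC)cc1OCc1ccccc1)C=C(OC)O[Si](C)(C)C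
A7 | alternative 3 | benzyl oct-2-ynoate | CCCCCC#CC(=O)OCc1ccccc1
A8 | alternative 3 | benzyl 4-[2-(benzyloxy)-4-methoxy-6-methylbenzoyloxy]-2-hydroxy-6-pentylbenzoate | CCCCCc1cc(OC(=O)c2c(C)cc(OC)cc2OCc2ccccc2)cc(O)c1C(=O)OCc1ccccc1
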